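**Plan**
Enabling feature: ring A of the flavone (C4a, C5, C6, C7, C8, C8a) carries four contiguous exocyclic oxygens on C5–C8. This is the C4O4 core of dimethyl squarate: the adjacent C6/C7 methoxy groups are its enol-ether carbons, and the one free OH at C5, peri to the C4 carbonyl, is a former ketene oxygen.
Retrosynthesis: cut C4a–C5 (retro-6π, then retro-4π back to a 4-methoxy-4-(4-pyranon-2-yl)cyclobutenone), then the O–methyl bond at C8, then C8–C8a (pyranonyl metal plus squarate C=O). Last come O1–C8a and C2–C3 of the pyranone (aroyl chloride plus 4-methoxybutenone enolate).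
Forward order: ring B is bought with its three methoxy groups and ring C is made first as a 2-aryl-4-pyranone. The four-membered ring is then attached at the pyranone carbon next to oxygen, and ring A is closed last by thermal ring expansion.
Stereochemistry: the target has none; the quaternary cyclobutenone carbon is made racemic and becomes sp2 in the last step.

Key step: step 7

Remark on the chemistry: the target SMILES holds no stereocentre and no stereogenic double bond. The compound is achiral, so the single enantiomer asked for is the compound itself, and the chiral intermediates are used as racemates.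

Step 1
Reactants: 1 2,4,5-trimethoxybenzoic acid
Product: 2 2,4,5-trimethoxybenzoyl chloride
Conditions: (COCl)2 (1.3 equiv), DMF (cat.), CH2Cl2, 0 °C → rt; evaporate, use crude
Reagents that add atoms: oxalyl chloride, O=C(Cl)C(=O)Cl
Why: DMF-catalysed (Vilsmeier-type) acid chloride formation runs without a Lewis acid, so the three aryl methyl ethers and the electron-rich ring should stay untouched.

Step 2
Reactants: 3 (E)-4-methoxybut-3-en-2-one; 2 2,4,5-trimethoxybenzoyl chloride
Product: 5 (4E)-5-methoxy-1-(2,4,5-trimethoxyphenyl)pent-4-ene-1,3-dione (largely enolised), via lithium dienolate 4 (not isolated)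
Conditions: 3 (2.1 equiv), LiHMDS (2.1 equiv), THF, −78 °C; then 2 (1.0 equiv), −78 °C; aq. NH4Cl
Reagents that add atoms: none
Why: Kinetic deprotonation of the vinylogous ester at its methyl group and C-acylation of the lithium enolate by the aroyl chloride (crossed Claisen-type acylation, first half of the standard γ-pyrone synthesis from 4-methoxybutenone) form the later C2–C3 bond, with the second equivalent of enolate taking up the acidic β-diketone proton.

Step 3
Reactants: 5 (4E)-5-methoxy-1-(2,4,5-trimethoxyphenyl)pent-4-ene-1,3-dione
Product: 6 2-(2,4,5-trimethoxyphenyl)-4H-pyran-4-one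
Conditions: TFA (cat.), toluene, rt
Reagents that add atoms: none
Why: Acid-catalysed 6-endo-trig oxa-Michael addition of the aroyl enol oxygen to the β-methoxyenone and loss of methanol (addition–elimination cyclocondensation) close ring C at O1–C8a, driven by formation of the conjugated γ-pyrone.

Step 4
Reactants: 6 2-(2,4,5-trimethoxyphenyl)-4H-pyran-4-one
Product: 8 2-iodo-6-(2,4,5-trimethoxyphenyl)-4H-pyran-4-one, via pyranon-2-ylzinc chloride 7 (not isolated)
Conditions: TMPZnCl·LiCl (1.2 equiv), THF, 25 °C; then I2 (1.3 equiv), THF, 0 °C, dark; aq. Na2S2O3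
Reagents that add atoms: iodine, II
Why: Deprotonative zincation with the magnesium-free TMP–zinc base removes the most acidic proton, the one next to the ring oxygen, as it does at C2 of chromones; the covalent C–Zn bond tolerates the pyranone carbonyl, iodinolysis fixes the site, and magnesium salts are excluded because carbonyl complexation would steer metalation to the carbons beside C=O.

Step 5
Reactants: 8 2-iodo-6-(2,4,5-trimethoxyphenyl)-4H-pyran-4-one; 9 dimethyl squarate (3,4-dimethoxycyclobut-3-ene-1,2-dione)
Product: 11 rac-4-hydroxy-2,3-dimethoxy-4-[4-oxo-6-(2,4,5-trimethoxyphenyl)-4H-pyran-2-yl]cyclobut-2-en-1-one, via pyranon-2-ylmagnesium chloride 10 (not isolated)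
Conditions: iPrMgCl·LiCl (1.05 equiv), THF, −78 °C, 20 min; cannulate into 9 (1.5 equiv), THF, −78 → −40 °C; aq. NH4Cl at −40 °C
Reagents that add atoms: none
Why: Iodine–magnesium exchange is fast at −78 °C on an electron-poor β-iodoenone-type C(sp2)–I bond (as with β-iodoacrylates, iodouracils and iodo-dioxinones) and should outrun attack on the cross-conjugated carbonyl; the alkenyl Grignard then adds 1,2 to one of the two equivalent squarate carbonyls (standard squarate carbonyl addition) to form C8–C8a, and the new quaternary carbinol centre is racemic because both partners are achiral, which does not matter since step 7 flattens it.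

Step 6
Reactants: 11 rac-4-hydroxy-2,3-dimethoxy-4-[4-oxo-6-(2,4,5-trimethoxyphenyl)-4H-pyran-2-yl]cyclobut-2-en-1-one
Product: 12 rac-2,3,4-trimethoxy-4-[4-oxo-6-(2,4,5-trimethoxyphenyl)-4H-pyran-2-yl]cyclobut-2-en-1-one
Conditions: MeI (10 equiv), Ag2O (2 equiv), 4 Å MS, MeCN, rt, dark
Reagents that add atoms: iodomethane, CI
Why: Purdie methylation etherifies 4-hydroxycyclobutenones under nearly neutral conditions, which avoids base-induced retro-addition or ring cleavage of the carbinol and also the O-alkylation of the pyranone carbonyl to a 4-methoxypyrylium salt that methyl triflate would risk; the stereocentre is not touched.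

Step 7
Reactants: 12 rac-2,3,4-trimethoxy-4-[4-oxo-6-(2,4,5-trimethoxyphenyl)-4H-pyran-2-yl]cyclobut-2-en-1-one
Product: 15 agehoustin E, 5-hydroxy-6,7,8-trimethoxy-2-(2,4,5-trimethoxyphenyl)-4H-chromen-4-one, via (Z)-dienylketene 13 (not isolated), via ring-closed keto tautomer 14 (not isolated)
Conditions: p-xylene (degassed, 0.02 M), 138 °C, Ar
Reagents that add atoms: none
Why: Heat breaks the bond between the carbonyl carbon and the quaternary carbon of 12 in a conrotatory 4π electrocyclic opening, giving dienylketene 13 (O=C5=C6–C7=C8–C8a=C4a in flavone numbering). Ring A is then closed by a thermal disrotatory 6π electrocyclisation that joins the ketene carbon C5 to pyranone C3 (= C4a), and the resulting 14 loses its doubly carbonyl-activated C4a proton by enolisation to give the aromatic C5 phenol 15, chelated to C4=O. The closest known reaction is the Moore rearrangement of squarate-derived 4-aryl-, 4-heteroaryl- and 4-alkenyl-4-alkoxycyclobutenones to hydroquinone monoethers; here the alkenyl partner is the C2=C3 bond of a 4-pyranone, whose weak aromaticity costs less to interrupt than that of a benzene ring. The selectivity required is torquoselectivity, because only the ketene with the heterocycle cis to the cumulene can cyclise: the donor methoxy group on the quaternary carbon turns outward and the π-accepting pyranonyl group inward, and any mis-rotated ketene can only revert to 12 and open again. Site selectivity is structural, since C3 is the only ring position within reach, and the polarity is matched, C3 being the nucleophilic α-carbon of the vinylogous ester and the ketene carbon the electrophile. No stereocentre is formed in the product (the racemic quaternary carbon of 12 and the transient C4a centre of 14 both end sp2), and because the former carbinol oxygen is already methylated the only hydroxyl liberated is the ketene oxygen at C5, while high dilution keeps that phenol from being acylated by unreacted ketene.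

**Compound list**
1 | 2,4,5-trimethoxybenzoic acid | COc1cc(OC)c(C(=O)O)cc1OC | starting material
2 | 2,4,5-trimethoxybenzoyl chloride | COc1cc(OC)c(C(=O)Cl)cc1OC | intermediate
3 | (E)-4-methoxybut-3-en-2-one | CO/C=C/C(C)=O | starting material
4 | lithium (3E)-4-methoxybuta-1,3-dien-2-olate | [Li]OC(=C)/C=C/OC | intermediate
5 | (4E)-5-methoxy-1-(2,4,5-trimethoxyphenyl)pent-4-ene-1,3-dione | CO/C=C/C(=O)CC(=O)c1cc(OC)c(OC)cc1OC | intermediate
6 | 2-(2,4,5-trimethoxyphenyl)-4H-pyran-4-one | COc1cc(OC)c(-c2cc(=O)cco2)cc1OC | intermediate
7 | chloro[4-oxo-6-(2,4,5-trimethoxyphenyl)-4H-pyran-2-yl]zinc (LiCl complex) | COc1cc(OC)c(-c2cc(=O)cc([Zn]Cl)o2)cc1OC | intermediate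
8 | 2-iodo-6-(2,4,5-trimethoxyphenyl)-4H-pyran-4-one | COc1cc(OC)c(-c2cc(=O)cc(I)o2)cc1OC | intermediate
9 | dimethyl squarate (3,4-dimethoxycyclobut-3-ene-1,2-dione) | COC1=C(OC)C(=O)C1=O | starting material
10 | chloro[4-oxo-6-(2,4,5-trimethoxyphenyl)-4H-pyran-2-yl]magnesium (LiCl complex) | COc1cc(OC)c(-c2cc(=O)cc([Mg]Cl)o2)cc1OC | intermediate
11 | rac-4-hydroxy-2,3-dimethoxy-4-[4-oxo-6-(2,4,5-trimethoxyphenyl)-4H-pyran-2-yl]cyclobut-2-en-1-one | COC1=C(OC)C(O)(c2cc(=O)cc(-c3cc(OC)c(OC)cc3OC)o2)C1=O | intermediate
12 | rac-2,3,4-trimethoxy-4-[4-oxo-6-(2,4,5-trimethoxyphenyl)-4H-pyran-2-yl]cyclobut-2-en-1-one | COC1=C(OC)C(OC)(c2cc(=O)cc(-c3cc(OC)c(OC)cc3OC)o2)C1=O | intermediate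
13 | (3Z)-2,3,4-trimethoxy-4-[4-oxo-6-(2,4,5-trimethoxyphenyl)-4H-pyran-2-yl]buta-1,3-dien-1-one | O=C=C(OC)/C(OC)=C(\c1cc(=O)cc(-c2cc(OC)c(OC)cc2OC)o1)OC | intermediate
14 | rac-6,7,8-trimethoxy-2-(2,4,5-trimethoxyphenyl)-4aH-chromene-4,5-dione | COC1=C(OC)C(OC)=C2OC(-c3cc(OC)c(OC)cc3OC)=CC(=O)C2C1=O | intermediate
15 | agehoustin E, 5-hydroxy-6,7,8-trimethoxy-2-(2,4,5-trimethoxyphenyl)-4H-chromen-4-one (achiral) | COc1cc(OC)c(-c2cc(=O)c3c(O)c(OC)c(OC)c(OC)c3o2)cc1OC | target

**Total step count:** 7.
**Longest linear sequence:** 7 steps (1 → 2 → 5 → 6 → 8 → 11 → 12 → 15). Compounds 3 and 9 enter as purchased partners. Step 7 is an isomerisation: 12 and 15 are both C21H22O9.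

**Steps most likely to fail**

Step 7. Closure of the ketene onto pyranone C3 may be slower than re-closure to the cyclobutenone, ketene dimerisation or capture of the ketene by the phenol already formed, so that material degrades on prolonged heating.
The fallback gives up the pericyclic construction of ring A and assembles the flavone by the Baker–Venkataraman route. It sets out from 2 and comes back at 15.
- Acid chloride 2 acylates the purchasable 1-(2-hydroxy-3,4,5,6-tetramethoxyphenyl)ethan-1-one F1 in pyridine at rt to give 2-acetyl-3,4,5,6-tetramethoxyphenyl 2,4,5-trimethoxybenzoate F2.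
- KOH in pyridine at 50 °C moves the aroyl group from oxygen to the acetyl carbon to give 1-(2-hydroxy-3,4,5,6-tetramethoxyphenyl)-3-(2,4,5-trimethoxyphenyl)propane-1,3-dione F3.
- H2SO4 in AcOH cyclodehydrates it to 5,6,7,8-tetramethoxy-2-(2,4,5-trimethoxyphenyl)-4H-chromen-4-one F4.
- BCl3 in CH2Cl2 at −78 → 0 °C, held by chelation to the C4 carbonyl, should cleave only the peri C5 methyl ether and give 15.

Step 5. The magnesiated pyranone may self-condense or be protonated before it meets the squarate. The exchange reagent may also attack the iodine-bearing carbon by addition–elimination instead of exchanging.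
The fallback drops the halogen–metal exchange and the Grignard reagent and uses the thermally robust organozinc as the nucleophile. It sets out from 6 and comes back at 11, bypassing 8 and 10, and makes no compound outside the list (F0).
- Compound 6 is zincated to 7 as in step 4.
- Anhydrous MgCl2 is added only after the metalation, so the regiochemistry is already fixed, and 9 follows.
- The Lewis-acid-accelerated carbonyl addition of the organozinc, known for aryl- and heteroarylzinc reagents with aldehydes and activated ketones, is run at 0–25 °C and quenched with aqueous NH4Cl.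

Step 6. Etherification of the hindered tertiary carbinol may stall. Forcing it may bring on alkylation at the pyranone carbonyl oxygen or retro-addition with loss of the heterocycle.
The fallback postpones the methylation until after the ring expansion. It sets out from 11 and comes back at 15.
- The free carbinol 11, whose hydroxyl is likewise an outward-rotating donor, is heated in degassed p-xylene at 138 °C. The same 4π/6π sequence should give 5,8-dihydroxy-6,7-dimethoxy-2-(2,4,5-trimethoxyphenyl)-4H-chromen-4-one F5.
- F5 is kept under argon; Na2S2O4 is used in the work-up should air oxidation to the quinone set in.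
- Me2SO4 (1.05 equiv) and K2CO3 in acetone under argon should then methylate only the C8 hydroxyl, because the C5 hydroxyl is tied up in the hydrogen bond to C4=O. This is the classical partial methylation of 5,8-dihydroxyflavones.

**Further compounds**
F1 | step 7 | 1-(2-hydroxy-3,4,5,6-tetramethoxyphenyl)ethan-1-one | CC(=O)c1c(O)c(OC)c(OC)c(OC)c1OC
F2 | step 7 | 2-acetyl-3,4,5,6-tetramethoxyphenyl 2,4,5-trimethoxybenzoate | CC(=O)c1c(OC(=O)c2cc(OC)c(OC)cc2OC)c(OC)c(OC)c(OC)c1OC
F3 | step 7 | 1-(2-hydroxy-3,4,5,6-tetramethoxyphenyl)-3-(2,4,5-trimethoxyphenyl)propane-1,3-dione | COc1cc(OC)c(C(=O)CC(=O)c2c(O)c(OC)c(OC)c(OC)c2OC)cc1OC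
F4 | step 7 | 5,6,7,8-tetramethoxy-2-(2,4,5-trimethoxyphenyl)-4H-chromen-4-one | COc1cc(OC)c(-c2cc(=O)c3c(OC)c(OC)c(OC)c(OC)c3o2)cc1OC
F0 | step 5 | none | none
F5 | step 6 | 5,8-dihydroxy-6,7-dimethoxy-2-(2,4,5-trimethoxyphenyl)-4H-chromen-4-one | COc1cc(OC)c(-c2cc(=O)c3c(O)c(OC)c(OC)c(O)c3o2)cc1OC
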